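Plan
1. The hardest feature is the contiguous triad C7 (carbinol)–C3–C4 on an oxolane whose two guaiacyl arms differ by a single oxygen. In addition, the ring oxygen must bridge C2/C5 while the C7–OH stays free.
2. Cuts: the first operation cuts the ring bond C4–C5 and the exocyclic bond CH2–aryl together, leaving an acyclic butenyl (boryl)methyl ether and an aryl bromide. The second cuts C7–C3, leaving a vanillin ester and a (Z)-allylboronate. The third cuts the Z-alkene, leaving two allyl building blocks.
3. Forward: the C4 chain is joined by cross-metathesis, then C7–C3 is made by allylboration. The only ring is then closed by C–C (not C–O) bond formation, with the second arene attached in the same event. Ester cleavage ends the route.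
4. Stereochemistry: C7 and C3 arise together in one catalytic event, where (R)-TRIP fixes the aldehyde face and the Z-alkene fixes the syn relation. C4 is relayed from C3 in the key step (trans, chair-like 5-exo transition state).
5. Enabling feature: the array O1–C5H2–C4H–CH2–aryl of the oxolane. C5 is an unsubstituted carbon next to the ring oxygen, which corresponds to a stabilised O–CH2 radical. C4 carries a one-carbon arm ending in an arene, which corresponds to a terminal vinyl group plus ArBr.
6. Consequence: the two arms enter at different oxidation levels from different building blocks (aldehyde versus aryl bromide), and no 7,9,9'-triol ever has to be cyclised selectively.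

Key step: step 7

Remark on numbering: oxolane O1, C2, C3 (bears the carbinol carbon C7), C4 (bears the benzylic CH2), C5. pin = pinacolato, Piv = pivaloyl.
Assumption: (R)-TRIP is taken to direct allyl-B(pin) reagents to the Re face of aryl aldehydes. Both enantiomers of the acid are commercial.

Step 1
Reactants: 1 vanillin
Product: 2 4-formyl-2-methoxyphenyl pivalate
Conditions: PivCl, Et3N, DMAP (cat.), CH2Cl2, 0 °C to rt
Reagents that add atoms: pivaloyl chloride CC(C)(C)C(=O)Cl
Why: DMAP-catalysed O-acylation of the phenol; the ester masks the phenol, makes the aldehyde more electrophilic and lowers the donor strength of the ring, which later protects the benzylic alcohol from ionisation and the arene from single-electron oxidation.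

Step 2
Reactants: 3 4-bromo-2-methoxyphenol
Product: 4 4-bromo-2-methoxyphenyl pivalate
Conditions: PivCl, Et3N, DMAP (cat.), CH2Cl2, 0 °C to rt
Reagents that add atoms: pivaloyl chloride CC(C)(C)C(=O)Cl
Why: The same O-acylation; the para-acyloxy group also makes the C–Br bond more prone to oxidative addition than that of a phenol ether.

Step 3
Reactants: 5 allyl alcohol, 6 2-(bromomethyl)-4,4,5,5-tetramethyl-1,3,2-dioxaborolane
Product: 8 2-[(prop-2-en-1-yloxy)methyl]-4,4,5,5-tetramethyl-1,3,2-dioxaborolane, via sodium prop-2-en-1-olate 7 (not isolated)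
Conditions: NaH, THF, 0 °C; then 6, 0 °C to rt
Reagents that add atoms: none
Why: Matteson-type substitution of an α-halomethylboronate (alkoxide attack at boron, 1,2-shift of the alkoxy group with loss of bromide) is the standard entry to alkoxymethylboronates and installs the future C5 on the future O1.

Step 4
Reactants: 8 2-[(prop-2-en-1-yloxy)methyl]-4,4,5,5-tetramethyl-1,3,2-dioxaborolane, 9 allylboronic acid pinacol ester
Product: 10 (Z)-2-{4-[(4,4,5,5-tetramethyl-1,3,2-dioxaborolan-2-yl)methoxy]but-2-en-1-yl}-4,4,5,5-tetramethyl-1,3,2-dioxaborolane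
Conditions: 9 (excess), Z-selective cyclometalated Ru–NHC nitrato catalyst (3 mol %), THF, 35 °C, ethylene vented
Reagents that add atoms: none
Why: Kinetically Z-selective olefin cross-metathesis of allyl-B(pin) with an unhindered terminal alkene is a known route to (Z)-γ-substituted allylboronates, and the alkyl-type O–CH2–B(pin) group is a spectator.

Step 5
Reactants: 2 4-formyl-2-methoxyphenyl pivalate, 10 (Z)-bis(boronate)
Product: 12 4-[(1R,2R)-1-hydroxy-2-{[(4,4,5,5-tetramethyl-1,3,2-dioxaborolan-2-yl)methoxy]methyl}but-3-en-1-yl]-2-methoxyphenyl pivalate, via O-boryl adduct 11 (not isolated)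
Conditions: (R)-TRIP (5 mol %), 4 Å MS, toluene, −30 °C; then aq. NaHCO3 (non-oxidative work-up)
Reagents that add atoms: none
Why: Chiral-phosphoric-acid-catalysed allylboration through a closed chair transition state: the Z geometry translates into the syn (1R,2R) relation of C7 and C3, the catalyst should expose the Re face of 2 and so set C7 as R, and only the allylic boronate reacts because the α-alkoxy boronate is inert to aldehydes.

Step 6
Reactants: 12 homoallylic alcohol
Product: 13 potassium trifluoro[({(2R)-2-[(R)-hydroxy(3-methoxy-4-pivaloyloxyphenyl)methyl]but-3-en-1-yl}oxy)methyl]borate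
Conditions: KHF2 (aq.), MeOH, rt; pinacol removed by repeated evaporation from aq. MeOH; acetone extraction
Reagents that add atoms: potassium hydrogen difluoride F.[F-].[K+]
Why: Standard boronate-to-trifluoroborate exchange gives the easily oxidised radical precursor, and the mild acidity should be tolerated because the para-acyloxy ring stabilises a C7 cation only weakly.

Step 7
Reactants: 13 potassium alkoxymethyltrifluoroborate, 4 4-bromo-2-methoxyphenyl pivalate
Product: 16 4-{[(3R,4R)-4-{(R)-hydroxy[3-methoxy-4-(pivaloyloxy)phenyl]methyl}oxolan-3-yl]methyl}-2-methoxyphenyl pivalate, via alkoxymethyl radical 14 (not isolated), via oxolanylmethyl radical 15 (not isolated)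
Conditions: Ir[dF(CF3)ppy]2(bpy)PF6 (2 mol %), NiCl2·dme/dtbbpy (3 mol %), K2HPO4, dioxane–DMA, blue LED, rt, dilute
Reagents that add atoms: none
Why: The excited Ir(III) photocatalyst oxidises 13 to the nucleophilic alkoxymethyl radical 14, which adds 5-exo-trig to the terminal vinyl group (new C5–C4 bond, closing the oxolane); the primary radical 15 is intercepted by the nickel catalyst carrying the aryl group of 4, reductive elimination from Ni(III) forges the CH2–aryl bond, and Ir(II) returns nickel to its low-valent state. The closest known reaction types are the Ni/photoredox cross-coupling of alkoxymethyltrifluoroborates with aryl bromides and the Ni-catalysed radical cyclisation–arylation (1,2-dicarbofunctionalisation) of alkene-tethered radical precursors, which gives 3-(arylmethyl)oxolanes and 5-(arylmethyl)pyrrolidinones. The only new stereocentre, C4, is controlled by C3: in the chair-like 5-exo transition state of this 4-substituted 2-oxahex-5-enyl radical the bulky CH(OH)Ar group sits pseudo-equatorial, which places it trans to the emerging CH2 arm and gives 4R, while C7 and C3 are not touched. The step needs ring closure to outrun direct nickel capture of 14, exo to beat endo closure, and electron transfer to select the C–B bond; the first is secured because cyclisation is unimolecular whereas capture is bimolecular in a catalyst kept at low concentration, the second by the usual stereoelectronic exo preference for an unsubstituted internal alkene carbon, and the third by the pivalates, which raise the oxidation potential of both arenes above that of the trifluoroborate. 1,5-Hydrogen transfer from C7–H to 14 is polarity-mismatched (nucleophilic radical, hydridic C–H), and the trans arrangement keeps 15 away from the C7 aryl ring, so neither C7 nor that ring should be disturbed.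

Step 8
Reactants: 16 bis(pivalate)
Product: 17 (R)-(4-hydroxy-3-methoxyphenyl)[(3R,4R)-4-(4-hydroxy-3-methoxybenzyl)oxolan-3-yl]methanol (CNP0234428.1)
Conditions: K2CO3, MeOH–THF, rt; then pH 7 phosphate buffer
Reagents that add atoms: none
Why: Base-mediated transesterification of two aryl esters proceeds at rt because phenoxide is a good leaving group, and it avoids the acid, hydride and hydrogenolysis conditions that could ionise or cleave the p-hydroxybenzylic C7–O bond, so C7 should keep its configuration.

Compound list
1 | vanillin | COc1cc(C=O)ccc1O | starting material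
2 | 4-formyl-2-methoxyphenyl pivalate | COc1cc(C=O)ccc1OC(=O)C(C)(C)C | intermediate
3 | 4-bromo-2-methoxyphenol | COc1cc(Br)ccc1O | starting material
4 | 4-bromo-2-methoxyphenyl pivalate | COc1cc(Br)ccc1OC(=O)C(C)(C)C | intermediate
5 | allyl alcohol | C=CCO | starting material
6 | 2-(bromomethyl)-4,4,5,5-tetramethyl-1,3,2-dioxaborolane | BrCB1OC(C)(C)C(C)(C)O1 | starting material
7 | sodium prop-2-en-1-olate | [Na+].[O-]CC=C | intermediate
8 | 2-[(prop-2-en-1-yloxy)methyl]-4,4,5,5-tetramethyl-1,3,2-dioxaborolane | C=CCOCB1OC(C)(C)C(C)(C)O1 | intermediate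
9 | allylboronic acid pinacol ester | C=CCB1OC(C)(C)C(C)(C)O1 | starting material
10 | (Z)-2-{4-[(4,4,5,5-tetramethyl-1,3,2-dioxaborolan-2-yl)methoxy]but-2-en-1-yl}-4,4,5,5-tetramethyl-1,3,2-dioxaborolane | CC1(C)OB(C/C=C\COCB2OC(C)(C)C(C)(C)O2)OC1(C)C | intermediate
11 | O-B(pin) borate of 12 (1R,2R) | CC1(C)OB(COC[C@@H](C=C)[C@@H](OB2OC(C)(C)C(C)(C)O2)c2ccc(OC(=O)C(C)(C)C)c(OC)c2)OC1(C)C | intermediate
12 | 4-[(1R,2R)-1-hydroxy-2-{[(4,4,5,5-tetramethyl-1,3,2-dioxaborolan-2-yl)methoxy]methyl}but-3-en-1-yl]-2-methoxyphenyl pivalate | CC1(C)OB(COC[C@@H](C=C)[C@@H](O)c2ccc(OC(=O)C(C)(C)C)c(OC)c2)OC1(C)C | intermediate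
13 | potassium trifluoro[({(2R)-2-[(R)-hydroxy(3-methoxy-4-pivaloyloxyphenyl)methyl]but-3-en-1-yl}oxy)methyl]borate | [K+].F[B-](F)(F)COC[C@@H](C=C)[C@@H](O)c1ccc(OC(=O)C(C)(C)C)c(OC)c1 | intermediate
14 | ({(2R)-2-[(R)-hydroxy(aryl)methyl]but-3-en-1-yl}oxy)methyl radical | [CH2]OC[C@@H](C=C)[C@@H](O)c1ccc(OC(=O)C(C)(C)C)c(OC)c1 | intermediate
15 | [(3R,4R)-4-{(R)-hydroxy(aryl)methyl}oxolan-3-yl]methyl radical | [CH2][C@H]1COC[C@@H]1[C@@H](O)c1ccc(OC(=O)C(C)(C)C)c(OC)c1 | intermediate
16 | 4-{[(3R,4R)-4-{(R)-hydroxy[3-methoxy-4-(pivaloyloxy)phenyl]methyl}oxolan-3-yl]methyl}-2-methoxyphenyl pivalate | COc1cc(C[C@H]2COC[C@@H]2[C@@H](O)c2ccc(OC(=O)C(C)(C)C)c(OC)c2)ccc1OC(=O)C(C)(C)C | intermediate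
17 | (R)-(4-hydroxy-3-methoxyphenyl)[(3R,4R)-4-(4-hydroxy-3-methoxybenzyl)oxolan-3-yl]methanol | COc1cc(C[C@H]2COC[C@@H]2[C@@H](O)c2ccc(O)c(OC)c2)ccc1O | target

Total step count: 8
Longest linear sequence: 6 (steps 3, 4, 5, 6, 7, 8, from allyl alcohol)

Steps most likely to fail

1. Step 7 (key step). Nickel may capture the radical before ring closure. Oxidative addition of the bromide may be slow, so that the radical is lost to hydrogen abstraction. The trans preference in the 5-exo closure may also erode.
The fallback attaches the arene first and closes the ring afterwards without nickel. It sets out from 12 and returns at 16.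
- Purchased 2-methoxy-4-vinylphenol F1 is pivaloylated (PivCl, Et3N) to 2-methoxy-4-vinylphenyl pivalate F2.
- E-selective cross-metathesis of 12 with F2 (second-generation chelated Ru–NHC catalyst, CH2Cl2, 40 °C) should give the (E)-styryl boronate F3.
- KHF2 in aqueous MeOH converts F3 into the styryl trifluoroborate F4.
- Irradiation of F4 with the Ir photocatalyst and a thiol as hydrogen-atom shuttle in aqueous DMA should close the ring by a Giese-type reductive 5-exo cyclisation onto the styrene. This closure is faster than onto a vinyl group and passes through the same chair-like transition state. The benzylic radical takes up hydrogen to give 16.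

2. Step 4. Z selectivity may be incomplete. Homodimerisation of either partner or secondary metathesis of the product would carry E-allylboronate, and thus the anti diastereomer, into step 5.
The fallback buys the Z geometry and changes the allyl metal. It sets out from 6, is joined by 2, and returns at 12.
- Purchased cis-but-2-ene-1,4-diol F5 (excess) is mono-alkylated (NaH, then 6) to the (Z)-hydroxy ether F6.
- Appel chlorination (PPh3, CCl4) should give the (Z)-allylic chloride F7 with retention of geometry.
- HSiCl3, CuCl (cat.) and iPr2NEt in Et2O convert F7 stereospecifically into the (Z)-allyltrichlorosilane F8.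
- Addition of F8 to 2 under a chiral bisphosphoramide Lewis base (CH2Cl2, −78 °C) should proceed through a closed chair at hexacoordinate silicon, giving the syn trichlorosilyl ether F9.
- Aqueous NaHCO3 work-up hydrolyses F9 to 12.

3. Step 5. The bulky pseudo-axial Z substituent may slow the catalysed pathway so far that the uncatalysed background reaction erodes the facial selectivity. The second boronate may also compete for the acid.
The fallback replaces asymmetric catalysis by resolution. It sets out from 2 and 10 and returns at 12.
- Uncatalysed thermal allylboration (toluene, rt to 40 °C) still gives only the syn relation through the closed chair. It delivers 11 together with its mirror image, the ent-borate F10.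
- Hydrolysis then gives 12 together with the (1S,2S)-alcohol F11.
- Acylative kinetic resolution with (S)-benzotetramisole and isobutyric anhydride should acylate the (1S)-carbinol faster, giving the (1S,2S)-isobutyrate F12.
- F12 is separated by chromatography from unreacted 12, at the cost of half of the material.

Further compounds
F1 | step 7 | 2-methoxy-4-vinylphenol (purchased) | C=Cc1ccc(O)c(OC)c1
F2 | step 7 | 2-methoxy-4-vinylphenyl pivalate | C=Cc1ccc(OC(=O)C(C)(C)C)c(OC)c1
F3 | step 7 | (E)-styryl boronate, (1R,2R)-1,4-bis(3-methoxy-4-pivaloyloxyphenyl)-2-{[(pinacolatoboryl)methoxy]methyl}but-3-en-1-ol | CC1(C)OB(COC[C@@H](/C=C/c2ccc(OC(=O)C(C)(C)C)c(OC)c2)[C@@H](O)c2ccc(OC(=O)C(C)(C)C)c(OC)c2)OC1(C)C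
F4 | step 7 | styryl trifluoroborate, potassium salt derived from F3 | [K+].F[B-](F)(F)COC[C@@H](/C=C/c1ccc(OC(=O)C(C)(C)C)c(OC)c1)[C@@H](O)c1ccc(OC(=O)C(C)(C)C)c(OC)c1
F5 | step 4 | cis-but-2-ene-1,4-diol (purchased) | OC/C=C\CO
F6 | step 4 | (Z)-4-[(4,4,5,5-tetramethyl-1,3,2-dioxaborolan-2-yl)methoxy]but-2-en-1-ol | OC/C=C\COCB1OC(C)(C)C(C)(C)O1
F7 | step 4 | (Z)-2-{[(4-chlorobut-2-en-1-yl)oxy]methyl}-4,4,5,5-tetramethyl-1,3,2-dioxaborolane | ClC/C=C\COCB1OC(C)(C)C(C)(C)O1
F8 | step 4 | (Z)-trichloro{4-[(4,4,5,5-tetramethyl-1,3,2-dioxaborolan-2-yl)methoxy]but-2-en-1-yl}silane | Cl[Si](Cl)(Cl)C/C=C\COCB1OC(C)(C)C(C)(C)O1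
F9 | step 4 | trichlorosilyl ether of 12 | CC1(C)OB(COC[C@@H](C=C)[C@@H](O[Si](Cl)(Cl)Cl)c2ccc(OC(=O)C(C)(C)C)c(OC)c2)OC1(C)C
F10 | step 5 | ent-borate, mirror image of 11 | CC1(C)OB(COC[C@H](C=C)[C@H](OB2OC(C)(C)C(C)(C)O2)c2ccc(OC(=O)C(C)(C)C)c(OC)c2)OC1(C)C
F11 | step 5 | (1S,2S)-alcohol, mirror image of 12 | CC1(C)OB(COC[C@H](C=C)[C@H](O)c2ccc(OC(=O)C(C)(C)C)c(OC)c2)OC1(C)C
F12 | step 5 | (1S,2S)-isobutyrate of F11 | CC1(C)OB(COC[C@H](C=C)[C@H](OC(=O)C(C)C)c2ccc(OC(=O)C(C)(C)C)c(OC)c2)OC1(C)C
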